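The bicoumarin is disconnected inside unit B (the 6,7-dihydroxycoumarin, primed atoms). Unit A (the 7-hydroxy-6,8-dimethoxycoumarin) stays intact as a 3-acetic ester. The feature used: C8a' (bonded to O1') and C4a' (bonded to C4') are adjacent carbons of a benzene ring that a mirror plane through the middle of the C6'–C7' bond maps onto itself. A symmetrical 4,5-dioxygenated benzyne therefore supplies that ring with no regiochemical question. In one flask the aryne, DMF and the ester enolate form O1'–C8a', C4a'–C4', C3'=C4' and O1'–C2', closing the pyranone ring of unit B on C3. The precursors are an ortho-silylaryl triflate carrying the protected catechol, DMF, and methyl 7-benzyloxy-6,8-dimethoxycoumarin-3-acetate.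

Key step: step 10

Remark on the chemistry: the unit B catechol travels as two benzyl ethers, not as a methylene acetal, because Lewis-acid opening of a methylenedioxy ring on an electron-poor coumarin would also endanger the crowded C8 methoxy group beside the freed O7. The carbon–oxygen skeleton of the aryne precursor and of the coupling product is unchanged, and one hydrogenolysis ends the route.

Step 1
Reactants: 1 3,4-bis(benzyloxy)benzaldehyde
Product: 3 3,4-bis(benzyloxy)phenol, via aryl formate 2 (not isolated)
Conditions: mCPBA, CH2Cl2, 0 °C to rt; then K2CO3 (cat.), MeOH, rt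
Reagents that add atoms: 3-chloroperoxybenzoic acid (mCPBA), O=C(OO)c1cccc(Cl)c1
Why: Baeyer–Villiger oxidation of an electron-rich benzaldehyde proceeds with aryl migration to the formate, which base-catalysed methanolysis cleaves to the phenol.

Step 2
Reactants: 3 3,4-bis(benzyloxy)phenol
Product: 4 4,5-bis(benzyloxy)-2-bromophenol
Conditions: NBS (1.0 equiv), MeCN, −20 to 0 °C, dark
Reagents that add atoms: N-bromosuccinimide, O=C1CCC(=O)N1Br
Why: Electrophilic aromatic bromination goes to C6, which is ortho to the hydroxyl and para to the C3 benzyloxy group, whereas C2 is squeezed between two oxygens.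

Step 3
Reactants: 4 4,5-bis(benzyloxy)-2-bromophenol
Product: 7 4,5-bis(benzyloxy)-2-(trimethylsilyl)phenyl trifluoromethanesulfonate, via silyl ether 5 (not isolated), via lithium phenolate 6 (not isolated)
Conditions: HMDS, THF, 70 °C, then evaporation; n-BuLi, THF, −78 °C; Tf2O, −78 °C to rt
Reagents that add atoms: hexamethyldisilazane, C[Si](C)(C)N[Si](C)(C)C; trifluoromethanesulfonic anhydride, O=S(=O)(OS(=O)(=O)C(F)(F)F)C(F)(F)F; n-butyllithium, [Li]CCCC (lithium appears only in 6)
Why: O-silylation, bromine–lithium exchange, retro-Brook 1,3 oxygen-to-carbon silyl shift and O-triflation form the standard telescoped entry to ortho-silylaryl triflates, and the benzyl ethers tolerate n-BuLi at −78 °C.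

Step 4
Reactants: 8 syringaldehyde (4-hydroxy-3,5-dimethoxybenzaldehyde)
Product: 9 4-(benzyloxy)-3,5-dimethoxybenzaldehyde
Conditions: BnBr, K2CO3, acetone, reflux
Reagents that add atoms: benzyl bromide, BrCc1ccccc1
Why: Williamson ether synthesis on the acidic para-formyl phenol installs the group that later shields O7 from the aryne and falls in the final hydrogenolysis.

Step 5
Reactants: 9 4-(benzyloxy)-3,5-dimethoxybenzaldehyde
Product: 10 4-(benzyloxy)-2-bromo-3,5-dimethoxybenzaldehyde
Conditions: NBS (1.05 equiv), MeCN, rt to 40 °C, dark
Reagents that add atoms: N-bromosuccinimide, O=C1CCC(=O)N1Br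
Why: In this electrophilic aromatic bromination the two open ring positions are equivalent, each ortho to one methoxy group and para to the other, and under ionic conditions neither the benzylic CH2 nor the plain phenyl ring competes.

Step 6
Reactants: 10 4-(benzyloxy)-2-bromo-3,5-dimethoxybenzaldehyde
Product: 11 2-(benzyloxy)-4-bromo-5-(dimethoxymethyl)-1,3-dimethoxybenzene (dimethyl acetal of 10)
Conditions: HC(OMe)3, p-TsOH (cat.), MeOH, reflux; Et3N quench
Reagents that add atoms: trimethyl orthoformate, COC(OC)OC
Why: Acid-catalysed acetalisation, driven by the orthoformate, masks the aldehyde so that neither the organolithium nor the peroxide of the next step can touch it.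

Step 7
Reactants: 11 2-(benzyloxy)-4-bromo-5-(dimethoxymethyl)-1,3-dimethoxybenzene
Product: 14 4-(benzyloxy)-2-hydroxy-3,5-dimethoxybenzaldehyde, via arylboronate 12 (not isolated), via phenol acetal 13 (not isolated)
Conditions: n-BuLi, THF, −78 °C; B(OMe)3, −78 °C to rt; 30% H2O2, aq NaOH, 0 °C; Na2SO3; then 2 M HCl, THF, rt
Reagents that add atoms: hydrogen peroxide, OO; water, O; trimethyl borate, COB(OC)OC (boron and two methoxy groups appear only in 12)
Why: This lithiation–borylation–oxidation sequence starts with a fast bromine–lithium exchange, borylates the aryllithium, oxidises the C–B bond by the usual boronate 1,2-shift while the acetal still guards against Dakin cleavage, and unmasks the aldehyde with acid once excess peroxide is destroyed.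

Step 8
Reactants: 14 4-(benzyloxy)-2-hydroxy-3,5-dimethoxybenzaldehyde; 15 succinic anhydride
Product: 16 2-[7-(benzyloxy)-6,8-dimethoxy-2-oxo-2H-chromen-3-yl]acetic acid
Conditions: 15 (4 equiv), anhydrous disodium succinate (NaO2CCH2CH2CO2Na), neat melt, 175 °C; aq NaHCO3, then HCl
Reagents that add atoms: none
Why: In this Perkin-type condensation, the classical entry to coumarin-3-acetic acids, the phenol is acylated by the anhydride, the aryl ester CH2 adds to the aldehyde in a six-membered intramolecular aldol and water is lost, so the tether sets the cis geometry that lactone formation needs.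

Step 9
Reactants: 16 2-[7-(benzyloxy)-6,8-dimethoxy-2-oxo-2H-chromen-3-yl]acetic acid
Product: 17 methyl 2-[7-(benzyloxy)-6,8-dimethoxy-2-oxo-2H-chromen-3-yl]acetate
Conditions: MeOH, H2SO4 (cat.), reflux
Reagents that add atoms: methanol, CO
Why: Fischer esterification converts the side-chain acid, while the coumarin lactone re-closes from any reversible opening and the benzyl and methyl ethers are inert.

Step 10
Reactants: 7 4,5-bis(benzyloxy)-2-(trimethylsilyl)phenyl trifluoromethanesulfonate; 17 methyl 2-[7-(benzyloxy)-6,8-dimethoxy-2-oxo-2H-chromen-3-yl]acetate; 18 N,N-dimethylformamide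
Product: 22 7-(benzyloxy)-3-[6,7-bis(benzyloxy)-2-oxo-2H-chromen-3-yl]-6,8-dimethoxy-2H-chromen-2-one (7,6',7'-tri-O-benzylarteminorin C), via aryne 19 (not isolated), via iminium phenolate 20 (not isolated), via aminolactone 21 (not isolated)
Conditions: CsF (6 equiv), 7 (2 equiv, slow addition), anhydrous 18 as solvent, 4 Å MS, rt then 50 °C
Reagents that add atoms: none
Why: CsF strips the silyl group of 7 and triflate leaves, giving the C2v-symmetric aryne 19; the DMF oxygen adds to it, the aryl anion closes on the iminium carbon, and the strained four-membered ring opens to the iminium phenolate (ortho-quinone methide) 20, which fixes O1'–C8a' and C4a'–C4'. The enolate of 17, started by fluoride and then sustained by the methoxide released later in the sequence, attacks the iminium carbon through its alpha carbon and makes the C3'–C4' bond. The phenolate closes the pyranone ring by 6-exo-trig addition–elimination at the methyl ester (O1'–C2') to give 21, and E1cB loss of dimethylamine installs C3'=C4'. The closest known reaction type is the three-component coupling of arynes, DMF and ester enolates or other active methylene compounds to coumarins. No stereocentre remains, since the two in 21 are erased by the elimination. The step needs site selectivity on the aryne (moot by symmetry, the oxygens sitting remote from the triple bond), capture of the aryne by DMF before the enolate (secured by DMF as solvent and slow addition of 7) and lactonisation at the right carbonyl (six-membered closure on the ester beats seven-membered attack on the unit A lactone), while 17 offers only one acidic CH2 and no free OH.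

Step 11
Reactants: 22 7,6',7'-tri-O-benzylarteminorin C
Product: 23 arteminorin C
Conditions: H2 (1 atm), 10% Pd/C, THF–MeOH, rt; filtration under argon
Reagents that add atoms: none
Why: Catalytic hydrogenolysis of aryl benzyl ethers is fast at 1 atm, cannot touch the methyl ethers and should outrun reduction of the two trisubstituted conjugated lactone alkenes when stopped after three equivalents of hydrogen.

Compound list
1 | 3,4-bis(benzyloxy)benzaldehyde | O=Cc1ccc(OCc2ccccc2)c(OCc2ccccc2)c1 | starting material
2 | 3,4-bis(benzyloxy)phenyl formate | O=COc1ccc(OCc2ccccc2)c(OCc2ccccc2)c1 | intermediate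
3 | 3,4-bis(benzyloxy)phenol | Oc1ccc(OCc2ccccc2)c(OCc2ccccc2)c1 | intermediate
4 | 4,5-bis(benzyloxy)-2-bromophenol | Oc1cc(OCc2ccccc2)c(OCc2ccccc2)cc1Br | intermediate
5 | [4,5-bis(benzyloxy)-2-bromophenoxy]trimethylsilane | C[Si](C)(C)Oc1cc(OCc2ccccc2)c(OCc2ccccc2)cc1Br | intermediate
6 | lithium 4,5-bis(benzyloxy)-2-(trimethylsilyl)phenolate | [Li+].[O-]c1cc(OCc2ccccc2)c(OCc2ccccc2)cc1[Si](C)(C)C | intermediate
7 | 4,5-bis(benzyloxy)-2-(trimethylsilyl)phenyl trifluoromethanesulfonate | C[Si](C)(C)c1cc(OCc2ccccc2)c(OCc2ccccc2)cc1OS(=O)(=O)C(F)(F)F | intermediate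
8 | syringaldehyde | COc1cc(C=O)cc(OC)c1O | starting material
9 | 4-(benzyloxy)-3,5-dimethoxybenzaldehyde | COc1cc(C=O)cc(OC)c1OCc1ccccc1 | intermediate
10 | 4-(benzyloxy)-2-bromo-3,5-dimethoxybenzaldehyde | COc1cc(C=O)c(Br)c(OC)c1OCc1ccccc1 | intermediate
11 | 2-(benzyloxy)-4-bromo-5-(dimethoxymethyl)-1,3-dimethoxybenzene | COc1cc(C(OC)OC)c(Br)c(OC)c1OCc1ccccc1 | intermediate
12 | dimethyl [3-(benzyloxy)-6-(dimethoxymethyl)-2,4-dimethoxyphenyl]boronate | COc1cc(C(OC)OC)c(B(OC)OC)c(OC)c1OCc1ccccc1 | intermediate
13 | 3-(benzyloxy)-6-(dimethoxymethyl)-2,4-dimethoxyphenol | COc1cc(C(OC)OC)c(O)c(OC)c1OCc1ccccc1 | intermediate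
14 | 4-(benzyloxy)-2-hydroxy-3,5-dimethoxybenzaldehyde | COc1cc(C=O)c(O)c(OC)c1OCc1ccccc1 | intermediate
15 | succinic anhydride | O=C1CCC(=O)O1 | starting material
16 | 2-[7-(benzyloxy)-6,8-dimethoxy-2-oxo-2H-chromen-3-yl]acetic acid | COc1cc2cc(CC(=O)O)c(=O)oc2c(OC)c1OCc1ccccc1 | intermediate
17 | methyl 2-[7-(benzyloxy)-6,8-dimethoxy-2-oxo-2H-chromen-3-yl]acetate | COC(=O)Cc1cc2cc(OC)c(OCc3ccccc3)c(OC)c2oc1=O | intermediate
18 | N,N-dimethylformamide | CN(C)C=O | starting material
19 | 4,5-bis(benzyloxy)benzyne | C1#CC=C(OCc2ccccc2)C(OCc2ccccc2)=C1 | intermediate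
20 | 4,5-bis(benzyloxy)-2-[(dimethyliminio)methyl]phenolate (ortho-quinone methide form) | C[N+](C)=Cc1cc(OCc2ccccc2)c(OCc2ccccc2)cc1[O-] | intermediate
21 | 7-(benzyloxy)-3-[6,7-bis(benzyloxy)-4-(dimethylamino)-2-oxo-3,4-dihydro-2H-chromen-3-yl]-6,8-dimethoxy-2H-chromen-2-one (both stereocentres transient and unassigned) | CN(C)C1c2cc(OCc3ccccc3)c(OCc3ccccc3)cc2OC(=O)C1c1cc2cc(OC)c(OCc3ccccc3)c(OC)c2oc1=O | intermediate
22 | 7-(benzyloxy)-3-[6,7-bis(benzyloxy)-2-oxo-2H-chromen-3-yl]-6,8-dimethoxy-2H-chromen-2-one | COc1cc2cc(-c3cc4cc(OCc5ccccc5)c(OCc5ccccc5)cc4oc3=O)c(=O)oc2c(OC)c1OCc1ccccc1 | intermediate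
23 | arteminorin C | COc1cc2cc(-c3cc4cc(O)c(O)cc4oc3=O)c(=O)oc2c(OC)c1O | target

Total step count: 11. Longest linear sequence: 8 (steps 4 to 11, from syringaldehyde). The aryne branch contributes steps 1 to 3.

Steps most likely to fail

1. Step 10. What may go wrong:
- Fluoride may enolise 17 too weakly, so the iminium phenolate is lost to traces of water or to oligomerisation.
- The enolate may be arylated directly by the aryne.
- The enolate may add in a conjugate sense to a second molecule of unit A.
- The liberated dimethylamine may consume aryne.

The fallback sets out from 3 and 16. Magnesium-mediated ortho-formylation of 3 (MgCl2, Et3N, paraformaldehyde, MeCN, reflux; Casnati–Skattebøl) at the open C6 position gives 4,5-bis(benzyloxy)-2-hydroxybenzaldehyde F1. Perkin–Oglialoro condensation of this aldehyde with acid 16 (Ac2O, Et3N, 110 °C) acylates the phenol through the mixed anhydride. It then closes the same pyranone ring by intramolecular aldol condensation and comes back to the route at 22.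

2. Step 8. What may go wrong:
- The aldol at the unactivated succinyl CH2 may be sluggish.
- The product acid may condense with a second aldehyde molecule to a symmetric dimer.
- The benzyl group may be lost in the hot acidic melt.

The fallback sets out from 14. Wittig olefination with dimethyl 2-(triphenylphosphoranylidene)butanedioate (toluene, reflux) gives dimethyl (E)-2-{[4-(benzyloxy)-2-hydroxy-3,5-dimethoxyphenyl]methylidene}butanedioate F2. Heating this diester in N,N-diethylaniline at about 210 °C isomerises the alkene and lactonises the phenol onto the conjugated ester. This is the known thermal Wittig route to 3-substituted coumarins. It comes back at 17 and bypasses step 9.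

3. Step 11. What may go wrong:
- The lactone alkenes may be saturated in competition with O-benzyl cleavage.
- Conversion may stall when partly deprotected material precipitates on the catalyst.
- The catechol may oxidise in air during filtration.

The fallback sets out from 22. It uses BCl3 with pentamethylbenzene in CH2Cl2 at −78 °C and a methanol quench at that temperature. This Lewis-acid benzyl transfer to a cation scavenger is fast enough at low temperature to leave aryl methyl ethers alone. It comes back at 23 and makes no new compound (F0).

Further compounds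
F1 | step 10 | 4,5-bis(benzyloxy)-2-hydroxybenzaldehyde | O=Cc1cc(OCc2ccccc2)c(OCc2ccccc2)cc1O
F2 | step 8 | dimethyl (E)-2-{[4-(benzyloxy)-2-hydroxy-3,5-dimethoxyphenyl]methylidene}butanedioate | COC(=O)C/C(C(=O)OC)=C\c1cc(OC)c(OCc2ccccc2)c(OC)c1O
F0 | step 11 | none | none
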